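**Plan**

1. Numbering used throughout: C1 (CH–OOH), C2, C3 (CH–OAc), C4 (C–CH3), C5, C6 (lactone CH–O), C7–C9, C10 (C=CH2); C11/C12 are the butenolide α-carbon and carbonyl, C13 the CH2OAc carbon, C14 the exocyclic CH2.
2. Retrosynthesis: C1–OOH with the C10=C14 shift goes back to an E C1=C10 olefin (ene reaction) and the acetates to a diol. The butenolide is cut at C7=C11 (metathesis) and O–C12 (ester) down to a C6 ketone. The carbocycle is cut at C8–C9 with C1–C6 re-formed.
3. Enabling feature: the Z C4=C5 olefin with its flanking carbons C3 and C6 fits into a cyclohexene. An E C1=C10 olefin together with a C6 carbonyl and a C6–C7 enolate is exactly what a [3,3] shift of a 1-vinyl-6-isopropenylcyclohex-2-en-1-ol leaves behind.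
4. Forward: the cyclohexene is made first from a quinone monoketal, the ten-membered ring arises from it by two-carbon ring expansion, the butenolide is then fused on at C6/C7, and the hydroperoxide comes last.
5. Stereochemistry: C3 comes from a catalytic asymmetric isopropenyl addition relayed by a cis-selective Luche reduction (the relay centre is erased in the rearrangement). C6 comes from an oxazaborolidine-catalysed ketone reduction and C1 from the face-selective ene reaction. 4Z is inherited from the cyclohexene and 1(10)E from the chair transition state.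

Key step: step 7

Remark: the ligand and oxazaborolidine enantiomers named below are those predicted by the usual empirical models; the mirror-image catalyst would be used if the first experiment showed the opposite sense.

**Route**

Step 1
Reactants: 1 4-methoxy-2-methylphenol
Product: 2 4,4-dimethoxy-2-methylcyclohexa-2,5-dien-1-one
Conditions: PhI(OAc)2, MeOH, 0 °C
Reagents that add atoms: methanol (SMILES CO)
Why: Oxidative dearomatisation of a para-methoxyphenol with (diacetoxyiodo)benzene in methanol is the standard entry to quinone monoketals, methanol capturing the oxidised ring at the carbon that already carries the methoxy group.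

Step 2
Reactants: 2 4,4-dimethoxy-2-methylcyclohexa-2,5-dien-1-one; 3 isopropenylboronic acid pinacol ester
Product: 4 (5S)-4,4-dimethoxy-2-methyl-5-(prop-1-en-2-yl)cyclohex-2-en-1-one
Conditions: [RhCl(C2H4)2]2 (2.5 mol %), (S,S)-2,5-diphenylbicyclo[2.2.2]octa-2,5-diene (5.5 mol %), aq. KOH, dioxane, 30 °C
Reagents that add atoms: none
Why: Hayashi–Miyaura asymmetric conjugate addition, in which the isopropenylrhodium species adds to the unsubstituted C5=C6 enone arm (the 2-methyl-substituted arm is far less reactive) and the chiral diene selects the enone face so that the new C5 centre is S, the (S,S) ligand being the enantiomer expected to give this sense by analogy with cyclohex-2-enone.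

Step 3
Reactants: 4 (5S)-4,4-dimethoxy-2-methyl-5-(prop-1-en-2-yl)cyclohex-2-en-1-one
Product: 5 (1S,5S)-4,4-dimethoxy-2-methyl-5-(prop-1-en-2-yl)cyclohex-2-en-1-ol
Conditions: NaBH4, CeCl3·7H2O, MeOH, −78 °C
Reagents that add atoms: none
Why: Luche 1,2-reduction, in which hydride attacks the carbonyl on the face opposite the C5 isopropenyl group so that the new C1 hydroxyl (the future C3 oxygen of the target, S) ends up cis to it, as in the reduction of other 5-substituted cyclohexenones to cis-alcohols.

Step 4
Reactants: 5 (1S,5S)-4,4-dimethoxy-2-methyl-5-(prop-1-en-2-yl)cyclohex-2-en-1-ol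
Product: 6 tert-butyl{[(1S,5S)-4,4-dimethoxy-2-methyl-5-(prop-1-en-2-yl)cyclohex-2-en-1-yl]oxy}dimethylsilane
Conditions: TBSCl, imidazole, DMF, rt
Reagents that add atoms: tert-butyldimethylsilyl chloride (SMILES CC(C)(C)[Si](C)(C)Cl)
Why: Standard silylation of a secondary allylic alcohol gives an ether that withstands the hydride, organometallic and amide bases that follow, and no stereocentre is touched.

Step 5
Reactants: 6 tert-butyl{[(1S,5S)-4,4-dimethoxy-2-methyl-5-(prop-1-en-2-yl)cyclohex-2-en-1-yl]oxy}dimethylsilane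
Product: 7 (4S,6S)-4-[(tert-butyldimethylsilyl)oxy]-3-methyl-6-(prop-1-en-2-yl)cyclohex-2-en-1-one
Conditions: pyridinium p-toluenesulfonate (cat.), acetone/H2O, rt
Reagents that add atoms: water (SMILES O)
Why: Mild acid-catalysed hydrolysis of the allylic dimethyl ketal, which ionises far more readily than the silyl ether, unmasks the enone; the isopropenyl-bearing C6 becomes epimerisable, but this centre is erased in step 7 and either epimer would lead to the same dienone.

Step 6
Reactants: 7 (4S,6S)-4-[(tert-butyldimethylsilyl)oxy]-3-methyl-6-(prop-1-en-2-yl)cyclohex-2-en-1-one; 8 vinylmagnesium bromide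
Product: 9 (1S,4S,6S)-4-[(tert-butyldimethylsilyl)oxy]-1-ethenyl-3-methyl-6-(prop-1-en-2-yl)cyclohex-2-en-1-ol
Conditions: CeCl3, THF, −78 °C; aqueous work-up
Reagents that add atoms: none
Why: Cerium-mediated 1,2-addition of the vinyl Grignard reagent suppresses enolisation and conjugate addition, and the nucleophile enters anti to the neighbouring isopropenyl group, so vinyl and isopropenyl are trans (new C1 centre S).

Step 7
Reactants: 9 (1S,4S,6S)-4-[(tert-butyldimethylsilyl)oxy]-1-ethenyl-3-methyl-6-(prop-1-en-2-yl)cyclohex-2-en-1-ol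
Product: 12 (2Z,4S,6E)-4-[(tert-butyldimethylsilyl)oxy]-3,7-dimethylcyclodeca-2,6-dien-1-one, via potassium alkoxide 10 (not isolated), via potassium enolate 11 (not isolated)
Conditions: KH, 18-crown-6, THF, 0 °C to 60 °C; then AcOH, −78 °C
Reagents that add atoms: none
Why: KH with 18-crown-6 converts the tertiary alcohol into the loosely ion-paired potassium alkoxide 10, whose oxyanion weakens the C1–C6 ring bond so that the [3,3] shift of the CH2=CH–C(O−)–CH–C(CH3)=CH2 unit forms C8–C9, breaks C1–C6 and gives enolate 11, which acetic acid protonates at C7. The closest known reaction type is the anionic oxy-Cope rearrangement of trans-1-vinyl-6-alkenylcyclohex-2-en-1-ols to (2Z,6E)-cyclodeca-2,6-dienones. The ten-membered ring closes by two-carbon ring expansion of the six-membered ring through a sigmatropic shift, not by end-to-end cyclisation, so high dilution is not required. No stereocentre is created; the carbinol and isopropenyl-bearing centres are erased and only C3 is carried on. The step needs E geometry at the new C1=C10 olefin and a regiodefined C6–C7 enolate: the chair transition state with the trans-disposed vinyl and isopropenyl groups both equatorial gives E, the cyclohexene double bond is carried over as Z C4=C5, and the enolate can only form towards C7. Formation of the delocalised enolate, which becomes a conjugated Z-enone on protonation, makes the shift irreversible.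

Step 8
Reactants: 12 (2Z,4S,6E)-4-[(tert-butyldimethylsilyl)oxy]-3,7-dimethylcyclodeca-2,6-dien-1-one
Product: 16 (2Z,4S,6E)-4-[(tert-butyldimethylsilyl)oxy]-3,7-dimethyl-10-methylidenecyclodeca-2,6-dien-1-one, via lithium enolate 13 (not isolated), via Mannich base 14 (not isolated), via trimethylammonium iodide 15 (not isolated)
Conditions: LiN(iPr)2, THF, −78 °C; CH2=NMe2+ I−, −78 °C to rt; MeI, CH2Cl2, rt; aq. NaHCO3
Reagents that add atoms: N,N-dimethylmethyleneiminium iodide, Eschenmoser's salt (SMILES C=[N+](C)C.[I-])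
Why: Kinetic deprotonation occurs at the only enolisable α-carbon (C10 of the dienone, C7 of the target), the enolate undergoes a Mannich reaction with Eschenmoser's salt, and exhaustive methylation followed by mild base eliminates trimethylamine to give the α-methylene ketone, no stereocentre being formed.

Step 9
Reactants: 16 (2Z,4S,6E)-4-[(tert-butyldimethylsilyl)oxy]-3,7-dimethyl-10-methylidenecyclodeca-2,6-dien-1-one
Product: 17 (1R,2Z,4S,6E)-4-[(tert-butyldimethylsilyl)oxy]-3,7-dimethyl-10-methylidenecyclodeca-2,6-dien-1-ol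
Conditions: (S)-1-methyl-3,3-diphenyltetrahydro-1H,3H-pyrrolo[1,2-c][1,3,2]oxazaborole (20 mol %), catecholborane, toluene, −78 °C
Reagents that add atoms: none
Why: Corey–Bakshi–Shibata reduction gives clean 1,2-reduction, and with the α-substituted 2-methylene arm as the large group and the C5 alkenyl CH arm as the small one the (S)-oxazaborolidine should deliver hydride to the face that gives the 1R alcohol (6R in target numbering), by the same model that leads from acetophenone to (R)-1-phenylethanol.

Step 10
Reactants: 18 ethyl 2-(hydroxymethyl)prop-2-enoate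
Product: 19 ethyl 2-({[tert-butyl(dimethyl)silyl]oxy}methyl)prop-2-enoate
Conditions: TBSCl, imidazole, CH2Cl2, 0 °C to rt
Reagents that add atoms: tert-butyldimethylsilyl chloride (SMILES CC(C)(C)[Si](C)(C)Cl)
Why: Standard silylation of a primary allylic alcohol, chosen so that C13–O and C3–O carry the same protecting group and are unveiled together later.

Step 11
Reactants: 19 ethyl 2-({[tert-butyl(dimethyl)silyl]oxy}methyl)prop-2-enoate
Product: 21 2-({[tert-butyl(dimethyl)silyl]oxy}methyl)prop-2-enoic acid, via lithium carboxylate 20 (not isolated)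
Conditions: LiOH, THF/H2O, 0 °C; then 1 M HCl to pH 4, 0 °C
Reagents that add atoms: lithium hydroxide (SMILES [Li+].[OH-])
Why: Saponification of an unhindered ethyl ester proceeds under conditions that leave the primary silyl ether intact, and brief cold acidification liberates the acid.

Step 12
Reactants: 17 (1R,2Z,4S,6E)-4-[(tert-butyldimethylsilyl)oxy]-3,7-dimethyl-10-methylidenecyclodeca-2,6-dien-1-ol; 21 2-({[tert-butyl(dimethyl)silyl]oxy}methyl)prop-2-enoic acid
Product: 22 (1R,2Z,4S,6E)-4-[(tert-butyldimethylsilyl)oxy]-3,7-dimethyl-10-methylidenecyclodeca-2,6-dien-1-yl 2-({[tert-butyl(dimethyl)silyl]oxy}methyl)prop-2-enoate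
Conditions: N,N'-dicyclohexylcarbodiimide, 4-(dimethylamino)pyridine (cat.), CH2Cl2, 0 °C to rt
Reagents that add atoms: none
Why: Steglich esterification acylates the doubly allylic secondary alcohol through its oxygen without ionising the C–O bond, so the C6 configuration is retained.

Step 13
Reactants: 22 (1R,2Z,4S,6E)-4-[(tert-butyldimethylsilyl)oxy]-3,7-dimethyl-10-methylidenecyclodeca-2,6-dien-1-yl 2-({[tert-butyl(dimethyl)silyl]oxy}methyl)prop-2-enoate
Product: 23 (3S,6R)-3,13-bis[(tert-butyldimethylsilyl)oxy]germacra-1(10)E,4Z,7(11)-trien-12,6-olide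
Conditions: second-generation Hoveyda–Grubbs catalyst [RuCl2(H2IMes)(=CH-C6H4-2-OiPr)] (10 mol %), toluene (5 mM), 80 °C
Reagents that add atoms: none
Why: Ring-closing metathesis between the two 1,1-disubstituted olefins closes the five-membered lactone with loss of ethene; the ring enforces the cis arrangement about the new tetrasubstituted C7=C11 bond, the trisubstituted ring olefins are poor partners for the ruthenium alkylidene, and no stereocentre is affected.

Step 14
Reactants: 23 (3S,6R)-3,13-bis[(tert-butyldimethylsilyl)oxy]germacra-1(10)E,4Z,7(11)-trien-12,6-olide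
Product: 24 (3S,6R)-3,13-dihydroxygermacra-1(10)E,4Z,7(11)-trien-12,6-olide
Conditions: HF·pyridine, pyridine, THF, 0 °C to rt
Reagents that add atoms: none
Why: Fluoride cleavage of both silyl ethers under buffered, weakly acidic conditions avoids the epimerisation at the lactone γ-carbon C6 that a basic fluoride source could cause.

Step 15
Reactants: 24 (3S,6R)-3,13-dihydroxygermacra-1(10)E,4Z,7(11)-trien-12,6-olide
Product: 25 (3S,6R)-3,13-diacetoxygermacra-1(10)E,4Z,7(11)-trien-12,6-olide
Conditions: Ac2O, pyridine, 4-(dimethylamino)pyridine (cat.), CH2Cl2, 0 °C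
Reagents that add atoms: acetic anhydride (SMILES CC(=O)OC(C)=O)
Why: Nucleophile-catalysed acetylation of the primary and the secondary allylic hydroxyl groups proceeds at oxygen, with retention at C3.

Step 16
Reactants: 25 (3S,6R)-3,13-diacetoxygermacra-1(10)E,4Z,7(11)-trien-12,6-olide
Product: 26 (1R,3S,6R)-3,13-diacetoxy-1-hydroperoxygermacra-4Z,7(11),10(14)-trien-12,6-olide (CNP0174966.1)
Conditions: O2, 5,10,15,20-tetraphenylporphyrin (cat.), visible light, CH2Cl2, −20 °C
Reagents that add atoms: dioxygen (SMILES O=O)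
Why: Schenck ene reaction of singlet oxygen at the most electron-rich olefin C1=C10 (C4=C5 is flanked by two acyloxy-bearing carbons and C7=C11 is conjugated to the lactone), with hydrogen abstraction from the C14 methyl group on the more substituted side of the olefin moving the double bond to C10=C14 and placing OOH on C1, as is typical of germacra-1(10)-enolides, and with oxygen expected to approach the outer face of the E-olefin in the preferred ring conformer to set 1R.

**Compound list**

1 | 4-methoxy-2-methylphenol | COc1ccc(O)c(C)c1 | starting material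
2 | 4,4-dimethoxy-2-methylcyclohexa-2,5-dien-1-one | COC1(OC)C=CC(=O)C(C)=C1 | intermediate
3 | isopropenylboronic acid pinacol ester | CC(=C)B1OC(C)(C)C(C)(C)O1 | starting material
4 | (5S)-4,4-dimethoxy-2-methyl-5-(prop-1-en-2-yl)cyclohex-2-en-1-one | COC1(OC)C=C(C)C(=O)C[C@H]1C(C)=C | intermediate
5 | (1S,5S)-4,4-dimethoxy-2-methyl-5-(prop-1-en-2-yl)cyclohex-2-en-1-ol | COC1(OC)C=C(C)[C@@H](O)C[C@H]1C(C)=C | intermediate
6 | tert-butyl{[(1S,5S)-4,4-dimethoxy-2-methyl-5-(prop-1-en-2-yl)cyclohex-2-en-1-yl]oxy}dimethylsilane | COC1(OC)C=C(C)[C@@H](O[Si](C)(C)C(C)(C)C)C[C@H]1C(C)=C | intermediate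
7 | (4S,6S)-4-[(tert-butyldimethylsilyl)oxy]-3-methyl-6-(prop-1-en-2-yl)cyclohex-2-en-1-one | O=C1C=C(C)[C@@H](O[Si](C)(C)C(C)(C)C)C[C@H]1C(C)=C | intermediate
8 | vinylmagnesium bromide | C=C[Mg]Br | starting material
9 | (1S,4S,6S)-4-[(tert-butyldimethylsilyl)oxy]-1-ethenyl-3-methyl-6-(prop-1-en-2-yl)cyclohex-2-en-1-ol (vinyl trans to isopropenyl) | C=C[C@]1(O)C=C(C)[C@@H](O[Si](C)(C)C(C)(C)C)C[C@H]1C(C)=C | intermediate
10 | potassium alkoxide of 9 | C=C[C@]1([O-])C=C(C)[C@@H](O[Si](C)(C)C(C)(C)C)C[C@H]1C(C)=C.[K+] | intermediate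
11 | potassium enolate of 12 (C6–C7 enolate in target numbering) | [K+].[O-]C1=CCC/C(C)=C/C[C@H](O[Si](C)(C)C(C)(C)C)/C(C)=C\1 | intermediate
12 | (2Z,4S,6E)-4-[(tert-butyldimethylsilyl)oxy]-3,7-dimethylcyclodeca-2,6-dien-1-one | O=C1/C=C(/C)[C@@H](O[Si](C)(C)C(C)(C)C)C/C=C(\C)CCC1 | intermediate
13 | lithium enolate of 12 | [Li+].[O-]C1=CCC/C(C)=C/C[C@H](O[Si](C)(C)C(C)(C)C)/C(C)=C\1 | intermediate
14 | (2Z,4S,6E)-4-[(tert-butyldimethylsilyl)oxy]-10-[(dimethylamino)methyl]-3,7-dimethylcyclodeca-2,6-dien-1-one (C10 epimers) | CN(C)CC1CC/C(C)=C/C[C@H](O[Si](C)(C)C(C)(C)C)/C(C)=C\C1=O | intermediate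
15 | trimethylammonium iodide derived from 14 | C[N+](C)(C)CC1CC/C(C)=C/C[C@H](O[Si](C)(C)C(C)(C)C)/C(C)=C\C1=O.[I-] | intermediate
16 | (2Z,4S,6E)-4-[(tert-butyldimethylsilyl)oxy]-3,7-dimethyl-10-methylidenecyclodeca-2,6-dien-1-one | C=C1CC/C(C)=C/C[C@H](O[Si](C)(C)C(C)(C)C)/C(C)=C\C1=O | intermediate
17 | (1R,2Z,4S,6E)-4-[(tert-butyldimethylsilyl)oxy]-3,7-dimethyl-10-methylidenecyclodeca-2,6-dien-1-ol | C=C1CC/C(C)=C/C[C@H](O[Si](C)(C)C(C)(C)C)/C(C)=C\[C@H]1O | intermediate
18 | ethyl 2-(hydroxymethyl)prop-2-enoate | C=C(CO)C(=O)OCC | starting material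
19 | ethyl 2-({[tert-butyl(dimethyl)silyl]oxy}methyl)prop-2-enoate | C=C(CO[Si](C)(C)C(C)(C)C)C(=O)OCC | intermediate
20 | lithium 2-({[tert-butyl(dimethyl)silyl]oxy}methyl)prop-2-enoate | [Li+].[O-]C(=O)C(=C)CO[Si](C)(C)C(C)(C)C | intermediate
21 | 2-({[tert-butyl(dimethyl)silyl]oxy}methyl)prop-2-enoic acid | C=C(CO[Si](C)(C)C(C)(C)C)C(=O)O | intermediate
22 | (1R,2Z,4S,6E)-4-[(tert-butyldimethylsilyl)oxy]-3,7-dimethyl-10-methylidenecyclodeca-2,6-dien-1-yl 2-({[tert-butyl(dimethyl)silyl]oxy}methyl)prop-2-enoate | C=C1CC/C(C)=C/C[C@H](O[Si](C)(C)C(C)(C)C)/C(C)=C\[C@H]1OC(=O)C(=C)CO[Si](C)(C)C(C)(C)C | intermediate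
23 | (3S,6R)-3,13-bis[(tert-butyldimethylsilyl)oxy]germacra-1(10)E,4Z,7(11)-trien-12,6-olide | C/C1=C\C[C@H](O[Si](C)(C)C(C)(C)C)/C(C)=C\[C@H]2OC(=O)C(CO[Si](C)(C)C(C)(C)C)=C2CC1 | intermediate
24 | (3S,6R)-3,13-dihydroxygermacra-1(10)E,4Z,7(11)-trien-12,6-olide | C/C1=C\C[C@H](O)/C(C)=C\[C@H]2OC(=O)C(CO)=C2CC1 | intermediate
25 | (3S,6R)-3,13-diacetoxygermacra-1(10)E,4Z,7(11)-trien-12,6-olide | C/C1=C\C[C@H](OC(C)=O)/C(C)=C\[C@H]2OC(=O)C(COC(C)=O)=C2CC1 | intermediate
26 | (1R,3S,6R)-3,13-diacetoxy-1-hydroperoxygermacra-4Z,7(11),10(14)-trien-12,6-olide (CNP0174966.1) | C=C1CCC2=C(COC(C)=O)C(=O)O[C@@H]2/C=C(/C)[C@@H](OC(C)=O)C[C@H]1OO | target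

**Step count**

Total: 16 steps. Longest linear sequence: 14 steps (steps 1–9 and 12–16); steps 10–11 prepare the acid side arm.

**Steps most likely to fail, with fallbacks**

1. Step 13 (metathesis). The ruthenium alkylidene may decay, or isomerise the olefins, before the slow ring closure between two 1,1-disubstituted alkenes to a tetrasubstituted olefin takes place. The fallback builds the butenolide by aldol chemistry; it sets out from dienone 12 (with ester 19 as the source of the three-carbon unit) and comes back at 23. Ozonolysis of 19 (O3, CH2Cl2, −78 °C; Me2S) would give ethyl 3-[(tert-butyldimethylsilyl)oxy]-2-oxopropanoate F1. The lithium enolate of 12 (LiN(iPr)2, THF, −78 °C) would add to the ketone carbonyl of F1 to give the aldol adduct F2, a mixture of epimers at C7 and C11, both of which are erased later. Reduction of the C6 ketone with the (S)-oxazaborolidine and catecholborane would give the diol ester F3, which lactonises with catalytic 1,8-diazabicyclo[5.4.0]undec-7-ene to the α-hydroxy lactone F4. Dehydration towards C7 (SOCl2, pyridine, 0 °C) would then give 23.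

2. Step 16 (photooxygenation). Oxygen may add to both faces of C1=C10, or abstract hydrogen from C2 or C9 instead of C14, on the diacetate. The fallback moves the ene reaction to the bis-silyl ether, whose bulky C3 substituent and different conformer population present the olefin differently, and carries the hydroperoxide in protected form; it sets out from 23 and comes back at 26. Photooxygenation of 23 under the conditions of step 16 would give the hydroperoxide F5. Treatment with 2-methoxypropene and catalytic pyridinium p-toluenesulfonate would mask it as the 2-methoxyprop-2-yl perketal F6. Desilylation (Bu4NF buffered with AcOH, THF, 0 °C) would give the perketal diol F7, and acetylation (Ac2O, pyridine) the perketal diacetate F8. Mild hydrolysis of the perketal (AcOH/THF/H2O, rt) would release 26.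

3. Step 9 (ketone reduction). The two alkenyl arms of the ketone may be discriminated too weakly by the catalyst, or the ring conformation may oppose it, so that C6 is formed with low selectivity. The fallback uses both epimers by separating them and inverting the wrong one during acylation; it sets out from 16 and comes back at 22. Luche reduction of 16 (NaBH4, CeCl3·7H2O, MeOH, −78 °C) would give 17 together with its C1 epimer, (1S,2Z,4S,6E)-4-[(tert-butyldimethylsilyl)oxy]-3,7-dimethyl-10-methylidenecyclodeca-2,6-dien-1-ol F9, which would be separated by chromatography. Alcohol 17 continues through step 12, while F9 would be esterified with acid 21 under Mitsunobu conditions (PPh3, diisopropyl azodicarboxylate, THF, 0 °C), the carboxylate displacing the activated oxygen with inversion to give the same ester 22.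

**Further compounds**

F1 | step 13 | ethyl 3-[(tert-butyldimethylsilyl)oxy]-2-oxopropanoate | CCOC(=O)C(=O)CO[Si](C)(C)C(C)(C)C
F2 | step 13 | ethyl 3-[(tert-butyldimethylsilyl)oxy]-2-hydroxy-2-[(3Z,5S,7E)-5-[(tert-butyldimethylsilyl)oxy]-4,8-dimethyl-2-oxocyclodeca-3,7-dien-1-yl]propanoate (epimers at the two new centres) | CCOC(=O)C(O)(CO[Si](C)(C)C(C)(C)C)C1CC/C(C)=C/C[C@H](O[Si](C)(C)C(C)(C)C)/C(C)=C\C1=O
F3 | step 13 | ethyl 3-[(tert-butyldimethylsilyl)oxy]-2-hydroxy-2-[(2R,3Z,5S,7E)-5-[(tert-butyldimethylsilyl)oxy]-2-hydroxy-4,8-dimethylcyclodeca-3,7-dien-1-yl]propanoate | CCOC(=O)C(O)(CO[Si](C)(C)C(C)(C)C)C1CC/C(C)=C/C[C@H](O[Si](C)(C)C(C)(C)C)/C(C)=C\[C@H]1O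
F4 | step 13 | (3S,6R)-3,13-bis[(tert-butyldimethylsilyl)oxy]-11-hydroxygermacra-1(10)E,4Z-dien-12,6-olide (epimers at C7 and C11) | C/C1=C\C[C@H](O[Si](C)(C)C(C)(C)C)/C(C)=C\[C@H]2OC(=O)C(O)(CO[Si](C)(C)C(C)(C)C)C2CC1
F5 | step 16 | (1R,3S,6R)-3,13-bis[(tert-butyldimethylsilyl)oxy]-1-hydroperoxygermacra-4Z,7(11),10(14)-trien-12,6-olide | C=C1CCC2=C(CO[Si](C)(C)C(C)(C)C)C(=O)O[C@@H]2/C=C(/C)[C@@H](O[Si](C)(C)C(C)(C)C)C[C@H]1OO
F6 | step 16 | (1R,3S,6R)-3,13-bis[(tert-butyldimethylsilyl)oxy]-1-[(2-methoxypropan-2-yl)peroxy]germacra-4Z,7(11),10(14)-trien-12,6-olide | C=C1CCC2=C(CO[Si](C)(C)C(C)(C)C)C(=O)O[C@@H]2/C=C(/C)[C@@H](O[Si](C)(C)C(C)(C)C)C[C@H]1OOC(C)(C)OC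
F7 | step 16 | (1R,3S,6R)-3,13-dihydroxy-1-[(2-methoxypropan-2-yl)peroxy]germacra-4Z,7(11),10(14)-trien-12,6-olide | C=C1CCC2=C(CO)C(=O)O[C@@H]2/C=C(/C)[C@@H](O)C[C@H]1OOC(C)(C)OC
F8 | step 16 | (1R,3S,6R)-3,13-diacetoxy-1-[(2-methoxypropan-2-yl)peroxy]germacra-4Z,7(11),10(14)-trien-12,6-olide | C=C1CCC2=C(COC(C)=O)C(=O)O[C@@H]2/C=C(/C)[C@@H](OC(C)=O)C[C@H]1OOC(C)(C)OC
F9 | step 9 | (1S,2Z,4S,6E)-4-[(tert-butyldimethylsilyl)oxy]-3,7-dimethyl-10-methylidenecyclodeca-2,6-dien-1-ol | C=C1CC/C(C)=C/C[C@H](O[Si](C)(C)C(C)(C)C)/C(C)=C\[C@@H]1O
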